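The α‑methylene‑γ‑butyrolactone (ring O–C6–C7–C11–C12, exocyclic C13; germacrane numbering) is read as a terminal allene (C7=C11=C13), an aldehyde (C6) and CO2 (C12). One zerovalent‑nickel carboxylative allylation joins allene 11 (C7–C10, C1, C13; C10 bought, C8 set by reagent control) with Z‑enal 4 (C3–C6). It forms C11–C12 and C6–C7 and, through a chelated Z‑allylnickel chair, sets the cis C6/C7 pair from C8; lactonisation follows on work‑up. Mitsunobu angeloylation then inverts C8, and a Nozaki–Hiyama–Kishi closure of C2–C3 builds the ten‑membered ring and C3.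

Key step: step 9

Remark on numbering: C1–C10 are the ring carbons, C11/C12/C13 the lactone carbons, C14 the methyl on C10, C15 the methyl on C4; bare numbers are compounds.
Assumption: the (R,R)‑bis‑sulfonamide boron controller is taken to deliver the 8S allenyl carbinol; if its sense of induction is the opposite, the (S,S)‑controller is used.
Assumption: the allylnickel adds to the aldehyde on the face of C7 syn to the C8 ether oxygen (8S gives 7S, 6R), which is why C8 is made 8S and inverted in step 11.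

Step 1
Reactants: 1 4‑methylfuran‑2(5H)‑one
Product: 2 (Z)‑4‑hydroxy‑N‑methoxy‑N,3‑dimethylbut‑2‑enamide
Conditions: MeNH(OMe)·HCl, iPrMgCl, THF, −20 to 0 °C
Reagents that add atoms: N,O‑dimethylhydroxylamine hydrochloride, CNOC.Cl
Why: Aminolysis of the lactone by the chloromagnesium amide of the Weinreb amine opens the butenolide, whose ring has already fixed the Z geometry of C4=C5 (C3 cis to C6).

Step 2
Reactants: 2 (Z)‑4‑hydroxy‑N‑methoxy‑N,3‑dimethylbut‑2‑enamide
Product: 3 (Z)‑4‑[(tert‑butyldiphenylsilyl)oxy]‑N‑methoxy‑N,3‑dimethylbut‑2‑enamide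
Conditions: TBDPSCl, imidazole, DMF, 0 °C
Reagents that add atoms: tert‑butyl(chloro)diphenylsilane, CC(C)(C)[Si](Cl)(c1ccccc1)c1ccccc1
Why: Silylation of the primary alcohol should outrun relactonisation and gives an ether that survives acid, DDQ and chromium reagents until step 15.

Step 3
Reactants: 3 (Z)‑4‑[(tert‑butyldiphenylsilyl)oxy]‑N‑methoxy‑N,3‑dimethylbut‑2‑enamide
Product: 4 (Z)‑4‑[(tert‑butyldiphenylsilyl)oxy]‑3‑methylbut‑2‑enal
Conditions: DIBAL‑H, THF, −78 °C; aq. Rochelle salt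
Reagents that add atoms: none
Why: Weinreb amide reduction stops at the aldehyde through the chelated aluminium hemiaminal and leaves the Z alkene untouched.

Step 4
Reactants: 5 (S)‑2‑methylglycidol
Product: 6 (R)‑2‑methylpent‑4‑ene‑1,2‑diol
Conditions: CH2=CHMgBr (3 equiv), CuI (10 mol %), THF, −30 to 0 °C
Reagents that add atoms: vinylmagnesium bromide, C=C[Mg]Br
Why: Copper‑catalysed Grignard opening of the 2,2‑disubstituted epoxide at its CH2 terminus leaves the purchased quaternary centre (future C10) untouched, and a Payne shift of this substrate is degenerate.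

Step 5
Reactants: 6 (R)‑2‑methylpent‑4‑ene‑1,2‑diol
Product: 7 (R)‑2,2,4‑trimethyl‑4‑(prop‑2‑en‑1‑yl)‑1,3‑dioxolane
Conditions: 2,2‑dimethoxypropane, PPTS (cat.), CH2Cl2, rt
Reagents that add atoms: 2,2‑dimethoxypropane, COC(C)(C)OC
Why: Transketalisation masks the tertiary C10 and primary C1 hydroxyls together as an acetonide.

Step 6
Reactants: 7 (R)‑2,2,4‑trimethyl‑4‑(prop‑2‑en‑1‑yl)‑1,3‑dioxolane
Product: 9 2‑[(4R)‑2,2,4‑trimethyl‑1,3‑dioxolan‑4‑yl]acetaldehyde, via ozonide 8 (not isolated)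
Conditions: O3, CH2Cl2, −78 °C; then PPh3, −78 °C to rt
Reagents that add atoms: ozone, [O-][O+]=O
Why: Ozonolysis with reductive work‑up cleaves the only alkene to the C8 aldehyde.

Step 7
Reactants: 9 2‑[(4R)‑2,2,4‑trimethyl‑1,3‑dioxolan‑4‑yl]acetaldehyde
Product: 10 (2S)‑1‑[(4R)‑2,2,4‑trimethyl‑1,3‑dioxolan‑4‑yl]penta‑3,4‑dien‑2‑ol
Conditions: (R,R)‑1,2‑diphenyl‑N,N′‑ditosylethane‑1,2‑diamine, BBr3, CH2Cl2, 0 °C to rt; allenyltributylstannane, 0 °C; then 9, toluene, −78 °C
Reagents that add atoms: allenyltributylstannane, C=C=C[Sn](CCCC)(CCCC)CCCC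
Why: Enantioselective propargylboration: the B‑propargyl diazaborolidine made in the flask adds to the aldehyde with allyl transposition (SE2′) through a chair, giving the allenyl carbinol with C8 (8S) set by the sulfonamide controller.

Step 8
Reactants: 10 (2S)‑1‑[(4R)‑2,2,4‑trimethyl‑1,3‑dioxolan‑4‑yl]penta‑3,4‑dien‑2‑ol
Product: 11 (4R)‑4‑{(2S)‑2‑[(4‑methoxybenzyl)oxy]penta‑3,4‑dien‑1‑yl}‑2,2,4‑trimethyl‑1,3‑dioxolane
Conditions: NaH, PMBCl, Bu4NI (cat.), THF/DMF, 0 °C to rt
Reagents that add atoms: 4‑methoxybenzyl chloride, COc1ccc(CCl)cc1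
Why: Williamson etherification gives a Lewis‑basic C8 ether that survives nickel, amidine base and mild acid and is later removed oxidatively.

Step 9
Reactants: 11 (4R)‑4‑{(2S)‑2‑[(4‑methoxybenzyl)oxy]penta‑3,4‑dien‑1‑yl}‑2,2,4‑trimethyl‑1,3‑dioxolane; 4 (Z)‑4‑[(tert‑butyldiphenylsilyl)oxy]‑3‑methylbut‑2‑enal
Product: 14 (4S,5R)‑5‑[(Z)‑3‑(tert‑butyldiphenylsilyloxy)‑2‑methylprop‑1‑enyl]‑4‑{(1S)‑1‑[(4‑methoxybenzyl)oxy]‑2‑[(4R)‑2,2,4‑trimethyl‑1,3‑dioxolan‑4‑yl]ethyl}‑3‑methylideneoxolan‑2‑one, via nickelalactone 12 (not isolated), via hydroxy acid 13 (not isolated)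
Conditions: Ni(cod)2 (1.1 equiv), DBU (2.5 equiv), CO2 (1 atm), THF, 0 °C; then 4 (1.3 equiv), 0 °C to rt; 0.5 M HCl, 0 °C; then PPTS (cat.), CH2Cl2, rt
Reagents that add atoms: carbon dioxide, O=C=O
Why: Zerovalent nickel couples the terminal C11=C13 π bond of the allene oxidatively with CO2 on the side away from C8, which makes C11–C12 and the 2‑carboxylato Z‑allylnickel 12 (nickel on C13, also held by the PMB ether oxygen); this adds to the aldehyde of 4 through a six‑membered chair at the substituted terminus, which makes C6–C7, and protonation then closes the lactone. The closest known reaction type is the nickel‑mediated sequential addition of CO2 and an aldehyde to a terminal allene (oxidative coupling of CO2 with a C=C bond, then allylmetal carbonyl addition). Ring closures: the oxanickelacycle forms by oxidative cyclisation, and the γ‑lactone by 5‑exo‑trig acyl substitution of O6 on C12 in syn hydroxy acid 13. C6 and C7: the Z‑allyl geometry with the enal residue equatorial in the chair should give the syn pair (cis lactone), and C8 fixes the face, with its hydrogen eclipsing the allyl plane (A(1,3) strain), C9 anti and the coordinating ether on the attack side, so 8S should give 7S and 6R. The step needs carboxylation at the central allene carbon, bond formation at C7 rather than C13, 1,2‑addition and retention of the Z‑enal; π‑allyl stabilisation, the closed transition state and addition of the enal at 0 °C only after the nickelacycle has formed should secure these.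

Step 10
Reactants: 14 lactone PMB ether (6R,7S,8S,10R)
Product: 15 (4S,5R)‑5‑[(Z)‑3‑(tert‑butyldiphenylsilyloxy)‑2‑methylprop‑1‑enyl]‑4‑{(1S)‑1‑hydroxy‑2‑[(4R)‑2,2,4‑trimethyl‑1,3‑dioxolan‑4‑yl]ethyl}‑3‑methylideneoxolan‑2‑one
Conditions: DDQ, CH2Cl2/pH 7 buffer, 0 °C
Reagents that add atoms: none
Why: Oxidative cleavage of the PMB ether frees only the C8 hydroxyl under near‑neutral conditions that do not promote translactonisation.

Step 11
Reactants: 15 C8 alcohol (8S)
Product: 16 (8R)‑angelate: (1R)‑1‑{(3S,4R... oxolanone core of 15)}‑2‑[(4R)‑2,2,4‑trimethyl‑1,3‑dioxolan‑4‑yl]ethyl (Z)‑2‑methylbut‑2‑enoate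
Conditions: angelic acid, PPh3, DIAD, toluene, 0 °C to rt
Reagents that add atoms: angelic acid, C/C=C(/C)C(=O)O
Why: Mitsunobu esterification: SN2 displacement of the alkoxyphosphonium by angelate inverts C8 (8S to 8R) and installs the ester under neutral conditions that should not isomerise angelate to tiglate.

Step 12
Reactants: 16 (8R)‑angelate acetonide
Product: 17 C1,C10‑diol (primary C1–OH, tertiary C10–OH)
Conditions: AcOH/H2O (4:1), 40 °C
Reagents that add atoms: none
Why: Mild acetal hydrolysis removes the acetonide while the TBDPS ether, lactone and angelate are stable.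

Step 13
Reactants: 17 C1,C10‑diol
Product: 18 α‑hydroxy aldehyde (C1 aldehyde, C10 tertiary alcohol)
Conditions: IBX, DMSO, rt
Reagents that add atoms: none
Why: IBX oxidises the primary alcohol of a 1,2‑diol to the aldehyde without glycol cleavage and cannot oxidise the tertiary alcohol.

Step 14
Reactants: 18 α‑hydroxy aldehyde
Product: 19 (E)‑vinyl iodide (C1=C2–I)
Conditions: CrCl2 (6 equiv), CHI3 (2 equiv), THF/dioxane, 0 °C to rt
Reagents that add atoms: iodoform, IC(I)I
Why: Takai olefination through the geminal dichromium species gives the E‑iodoalkene and tolerates the lactone, esters and free tertiary alcohol.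

Step 15
Reactants: 19 (E)‑vinyl iodide TBDPS ether
Product: 20 primary allylic alcohol (C3–OH)
Conditions: HF·pyridine, pyridine, THF, 0 °C to rt
Reagents that add atoms: none
Why: Buffered fluoride desilylation frees the C3 alcohol without base that could isomerise the angelate or open the lactone.

Step 16
Reactants: 20 primary allylic alcohol
Product: 21 (Z)‑enal (C3 aldehyde) with (E)‑vinyl iodide
Conditions: MnO2, CH2Cl2, rt
Reagents that add atoms: none
Why: MnO2 oxidises only the allylic primary alcohol, and its neutral surface should keep the Z geometry of C4=C5.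

Step 17
Reactants: 21 (Z)‑enal with (E)‑vinyl iodide
Product: 22 macrocyclic C3 alcohol (3R,6R,7S,8R,10R), the 3‑deacetyl target
Conditions: CrCl2 (8 equiv), NiCl2 (2 mol %), DMSO/THF, rt, 2 mM, slow addition
Reagents that add atoms: none
Why: Nozaki–Hiyama–Kishi reaction: the nickel‑catalysed alkenylchromium from the E‑iodide adds to the aldehyde with retention of both alkene geometries and closes C2–C3; C3 is set by substrate control, because the Z‑enal reacts s‑trans with C6–H eclipsing the C4=C5 plane (A(1,3) strain), so C2, tethered through C7, should reach the aldehyde face that gives 3R.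

Step 18
Reactants: 22 macrocyclic C3 alcohol
Product: 23 CNP0181631.1
Conditions: Ac2O, pyridine, DMAP (cat.), CH2Cl2, 0 °C
Reagents that add atoms: acetic anhydride, CC(=O)OC(C)=O
Why: Acylation of the secondary bis‑allylic alcohol is far faster than that of the tertiary C10 alcohol, which stays free.

Compound list
1 | 4‑methylfuran‑2(5H)‑one | CC1=CC(=O)OC1 | starting material
2 | (Z)‑4‑hydroxy‑N‑methoxy‑N,3‑dimethylbut‑2‑enamide | OC/C(C)=C\C(=O)N(C)OC | intermediate
3 | (Z)‑4‑[(tert‑butyldiphenylsilyl)oxy]‑N‑methoxy‑N,3‑dimethylbut‑2‑enamide | CC(C)(C)[Si](OC/C(C)=C\C(=O)N(C)OC)(c1ccccc1)c1ccccc1 | intermediate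
4 | (Z)‑4‑[(tert‑butyldiphenylsilyl)oxy]‑3‑methylbut‑2‑enal (C3–C6, C15) | CC(C)(C)[Si](OC/C(C)=C\C=O)(c1ccccc1)c1ccccc1 | intermediate
5 | (S)‑2‑methylglycidol, (S)‑(2‑methyloxiran‑2‑yl)methanol | OC[C@]1(C)OC1 | starting material
6 | (R)‑2‑methylpent‑4‑ene‑1,2‑diol | OC[C@](C)(O)CC=C | intermediate
7 | (R)‑2,2,4‑trimethyl‑4‑(prop‑2‑en‑1‑yl)‑1,3‑dioxolane | CC1(C)OC[C@@](C)(CC=C)O1 | intermediate
8 | ozonide of 7, 3‑{[(4R)‑2,2,4‑trimethyl‑1,3‑dioxolan‑4‑yl]methyl}‑1,2,4‑trioxolane (not isolated) | CC1(C)OC[C@@](C)(CC2OCOO2)O1 | intermediate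
9 | 2‑[(4R)‑2,2,4‑trimethyl‑1,3‑dioxolan‑4‑yl]acetaldehyde | CC1(C)OC[C@@](C)(CC=O)O1 | intermediate
10 | (2S)‑1‑[(4R)‑2,2,4‑trimethyl‑1,3‑dioxolan‑4‑yl]penta‑3,4‑dien‑2‑ol | CC1(C)OC[C@@](C)(C[C@H](O)C=C=C)O1 | intermediate
11 | (4R)‑4‑{(2S)‑2‑[(4‑methoxybenzyl)oxy]penta‑3,4‑dien‑1‑yl}‑2,2,4‑trimethyl‑1,3‑dioxolane | CC1(C)OC[C@@](C)(C[C@H](OCc2ccc(OC)cc2)C=C=C)O1 | intermediate
12 | nickelalactone, 2‑carboxylato (Z)‑allylnickel from 11 and CO2, DBU ligands on nickel not drawn (not isolated) | O=C1O[Ni]C/C1=C\[C@@H](OCc1ccc(OC)cc1)C[C@]1(C)COC(C)(C)O1 | intermediate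
13 | syn γ‑hydroxy‑α‑methylene acid (6R,7R,8S,10R) (not isolated) | C=C(C(=O)O)[C@H]([C@H](O)/C=C(/C)CO[Si](c1ccccc1)(c1ccccc1)C(C)(C)C)[C@@H](OCc1ccc(OC)cc1)C[C@]1(C)COC(C)(C)O1 | intermediate
14 | cis α‑methylene lactone, 8S PMB ether, TBDPS ether, acetonide (6R,7S,8S,10R) | C=C1C(=O)O[C@H](/C=C(/C)CO[Si](c2ccccc2)(c2ccccc2)C(C)(C)C)[C@@H]1[C@@H](OCc1ccc(OC)cc1)C[C@]1(C)COC(C)(C)O1 | intermediate
15 | cis α‑methylene lactone, free 8S alcohol | C=C1C(=O)O[C@H](/C=C(/C)CO[Si](c2ccccc2)(c2ccccc2)C(C)(C)C)[C@@H]1[C@@H](O)C[C@]1(C)COC(C)(C)O1 | intermediate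
16 | cis α‑methylene lactone, 8R angelate, acetonide | C=C1C(=O)O[C@H](/C=C(/C)CO[Si](c2ccccc2)(c2ccccc2)C(C)(C)C)[C@@H]1[C@H](OC(=O)/C(C)=C\C)C[C@]1(C)COC(C)(C)O1 | intermediate
17 | C1,C10‑diol of 16 | C=C1C(=O)O[C@H](/C=C(/C)CO[Si](c2ccccc2)(c2ccccc2)C(C)(C)C)[C@@H]1[C@H](OC(=O)/C(C)=C\C)C[C@@](C)(O)CO | intermediate
18 | α‑hydroxy aldehyde (C1 aldehyde) | C=C1C(=O)O[C@H](/C=C(/C)CO[Si](c2ccccc2)(c2ccccc2)C(C)(C)C)[C@@H]1[C@H](OC(=O)/C(C)=C\C)C[C@@](C)(O)C=O | intermediate
19 | (E)‑vinyl iodide, TBDPS ether | C=C1C(=O)O[C@H](/C=C(/C)CO[Si](c2ccccc2)(c2ccccc2)C(C)(C)C)[C@@H]1[C@H](OC(=O)/C(C)=C\C)C[C@@](C)(O)/C=C/I | intermediate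
20 | (E)‑vinyl iodide, free C3 allylic alcohol | C=C1C(=O)O[C@H](/C=C(/C)CO)[C@@H]1[C@H](OC(=O)/C(C)=C\C)C[C@@](C)(O)/C=C/I | intermediate
21 | (E)‑vinyl iodide, (Z)‑enal | C=C1C(=O)O[C@H](/C=C(/C)C=O)[C@@H]1[C@H](OC(=O)/C(C)=C\C)C[C@@](C)(O)/C=C/I | intermediate
22 | macrocyclic 3R alcohol, 3‑deacetyl target | C=C1C(=O)O[C@@H]2/C=C(/C)[C@H](O)/C=C/[C@](C)(O)C[C@@H](OC(=O)/C(C)=C\C)[C@H]12 | intermediate
23 | CNP0181631.1 | C=C1C(=O)O[C@@H]2/C=C(/C)[C@H](OC(C)=O)/C=C/[C@](C)(O)C[C@@H](OC(=O)/C(C)=C\C)[C@H]12 | target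

Total step count: 18. Longest linear sequence: 15 steps (steps 4–18 from 5); the enal branch (steps 1–3) joins at step 9.

Steps most likely to fail

1. Step 9. The Z‑allylnickel may isomerise to the E form before it adds, which would give the trans lactone. The facial selectivity relative to C8 may be poor or opposite. DBU may isomerise the Z‑enal. The fallback sets out from 11 and 4 and returns at 14, making the two C–C bonds in separate known operations. Pt(dba)2/PCy3‑catalysed diboration of the terminal C11=C13 bond of 11 with B2pin2 should give the (Z)‑2,3‑bis(pinacolboryl)alkene F1. Its allylboronate adds to 4 (toluene, rt) through the chair at C7 to give the syn homoallylic alcohol that keeps the C11 vinyl boronate F2. NaOMe then I2 converts this into the vinyl iodide F3. Pd(PPh3)4, CO (1 atm) and Et3N then close the α‑methylene lactone by cyclocarbonylation to 14.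

2. Step 17. The facial selectivity of the ring‑closing addition at C3 may be poor, and intermolecular coupling competes if dilution is insufficient. The fallback sets out from 21 and returns at 22. The same closure is run without demand on the C3 ratio and gives 22 mixed with its C3 epimer F4. MnO2 oxidises both to the single cross‑conjugated macrocyclic dienone F5. Corey–Bakshi–Shibata reduction ((S)‑Me‑oxazaborolidine, BH3·SMe2, antipode if needed) then sets C3 under reagent control to give 22.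

3. Step 11. The hindered alkoxyphosphonium may eliminate towards C7 or C9, react with retention through participation of the lactone carbonyl, or the angelate may isomerise. The fallback sets out from 15 and returns at 16. ClCH2SO2Cl/pyridine gives the C8 chloromethanesulfonate F6. Cesium angelate with 18‑crown‑6 in toluene at 40 °C displaces it with inversion to 16.

Further compounds
F1 | step 9 | (Z)‑2,3‑bis(pinacolboryl)alkene from terminal diboration of 11 | CC1(C)OB(C/C(B2OC(C)(C)C(C)(C)O2)=C\[C@@H](OCc2ccc(OC)cc2)C[C@]2(C)COC(C)(C)O2)OC1(C)C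
F2 | step 9 | syn homoallylic alcohol with C11 vinyl boronate, same C6, C7, C8, C10 configuration as 13 | C=C(B1OC(C)(C)C(C)(C)O1)[C@H]([C@H](O)/C=C(/C)CO[Si](c1ccccc1)(c1ccccc1)C(C)(C)C)[C@@H](OCc1ccc(OC)cc1)C[C@]1(C)COC(C)(C)O1
F3 | step 9 | syn homoallylic alcohol with C11 vinyl iodide | C=C(I)[C@H]([C@H](O)/C=C(/C)CO[Si](c1ccccc1)(c1ccccc1)C(C)(C)C)[C@@H](OCc1ccc(OC)cc1)C[C@]1(C)COC(C)(C)O1
F4 | step 17 | C3 epimer of 22 | C=C1C(=O)O[C@@H]2/C=C(/C)[C@@H](O)/C=C/[C@](C)(O)C[C@@H](OC(=O)/C(C)=C\C)[C@H]12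
F5 | step 17 | macrocyclic C3 dienone | C=C1C(=O)O[C@@H]2/C=C(/C)C(=O)/C=C/[C@](C)(O)C[C@@H](OC(=O)/C(C)=C\C)[C@H]12
F6 | step 11 | C8 chloromethanesulfonate of 15 | C=C1C(=O)O[C@H](/C=C(/C)CO[Si](c2ccccc2)(c2ccccc2)C(C)(C)C)[C@@H]1[C@@H](OS(=O)(=O)CCl)C[C@]1(C)COC(C)(C)O1
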